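Ring C of the isoflavan (O1, C2, C3, C4, C4a, C8a) is read as an indane ring plus O1: without O1, C2 is bonded to C8a and C4 is C3 of a 1-indanone. Everything rests on re-inserting that oxygen. In step 6 a peracid converts the enantioenriched indanone 7 into dihydrocoumarin 8, forming O1–C8a and O1–C2 and ring C in one operation while the C4 centre, set earlier, is only a spectator. The precursor is a (3S)-6-benzyloxy-3-arylindan-1-one whose ring D carries two benzyl ethers and a para diisopropylcarbamate, chosen to damp ring D towards the oxidant and to leave no acid-sensitive group. Ring B and ring F are added afterwards.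

Key step: step 6

Abbreviations: ArD = 2,6-bis(benzyloxy)-4-[(N,N-diisopropylcarbamoyl)oxy]phenyl; ArB = 3-(benzyloxy)-2,4-dimethoxyphenyl.

Assumption: the ligand antipode written in step 17 is the one expected to give the 2S flavanone; should a pilot run show the opposite sense, the mirror-image ligand is used and nothing else changes. Step 5 is written for whichever ligand antipode gives the 3S indanone in a pilot run.

Step 1
Reactants: 1 3,5-bis(benzyloxy)phenol
Product: 2 2,6-bis(benzyloxy)-4-hydroxybenzaldehyde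
Conditions: POCl3, DMF, 0 °C to rt; aq. NaOAc
Reagents that add atoms: N,N-dimethylformamide, CN(C)C=O (formyl carbon); water, O (carbonyl oxygen)
Why: Vilsmeier–Haack formylation, in which the chloroiminium ion attacks the ring carbon para to the free hydroxyl (activated by all three oxygens) and hydrolysis should give the aldehyde, the hydrogen-bonded ortho isomer being the expected minor product that is removed by crystallisation.

Step 2
Reactants: 2 2,6-bis(benzyloxy)-4-hydroxybenzaldehyde
Product: 3 3,5-bis(benzyloxy)-4-formylphenyl N,N-diisopropylcarbamate (ArD–CHO)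
Conditions: i-Pr2NCOCl, K2CO3, MeCN, 80 °C
Reagents that add atoms: N,N-diisopropylcarbamoyl chloride, CC(C)N(C(C)C)C(Cl)=O
Why: O-carbamoylation of the phenoxide (acyl substitution) should be clean because the para-formyl phenol is acidic and the molecule has no other nucleophilic site.

Step 3
Reactants: 4 1-(2-bromo-5-hydroxyphenyl)ethanone
Product: 5 1-[5-(benzyloxy)-2-bromophenyl]ethanone
Conditions: BnBr, K2CO3, DMF, rt
Reagents that add atoms: benzyl bromide, BrCc1ccccc1
Why: Williamson ether synthesis on the phenoxide, to which the aryl bromide and the methyl ketone are inert under carbonate at room temperature.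

Step 4
Reactants: 5 1-[5-(benzyloxy)-2-bromophenyl]ethanone; 3 3,5-bis(benzyloxy)-4-formylphenyl N,N-diisopropylcarbamate
Product: 6 (E)-1-[5-(benzyloxy)-2-bromophenyl]-3-ArD-prop-2-en-1-one
Conditions: KOH, EtOH/THF, rt
Reagents that add atoms: none
Why: Claisen–Schmidt condensation, in which the ketone enolate adds to the non-enolisable aldehyde and dehydration should give the E-enone, the hindered diisopropylcarbamate resisting hydroxide at room temperature.

Step 5
Reactants: 6 (E)-1-[5-(benzyloxy)-2-bromophenyl]-3-ArD-prop-2-en-1-one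
Product: 7 (3S)-6-(benzyloxy)-3-ArD-indan-1-one
Conditions: Pd(OAc)2 (5 mol %), 3,5-Xyl-MeO-BIPHEP (7 mol %, the enantiomer that delivers the 3S indanone), HCO2Na, DMF, 80 °C
Reagents that add atoms: none
Why: Asymmetric intramolecular reductive Heck reaction, in which zerovalent palladium inserts into the C–Br bond, the aryl group adds to the enone β-carbon (formal 5-endo closure), the palladium enolate is protonated and formate returns divalent palladium to the zerovalent state, the chiral bisphosphine choosing the enone face so that C3 is formed as S.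

Step 6
Reactants: 7 (3S)-6-(benzyloxy)-3-ArD-indan-1-one
Product: 8 (4S)-7-(benzyloxy)-4-ArD-3,4-dihydrocoumarin
Conditions: m-CPBA (1.2 equiv), NaHCO3, CH2Cl2, 0 °C to rt
Reagents that add atoms: 3-chloroperbenzoic acid, OOC(=O)c1cccc(Cl)c1
Why: The peracid adds to the C1 carbonyl to give a tetrahedral peroxy adduct, and the aryl carbon C7a (the future C8a) shifts from carbon to the neighbouring peroxide oxygen as 3-chlorobenzoate leaves, so that O1–C8a and O1–C2 arise in one event; this is the Baeyer–Villiger oxidation, a reaction type known for 3-arylindan-1-ones going to 4-aryl-3,4-dihydrocoumarins. Ring C is closed by ring expansion, a 1,2-shift that enlarges the five-membered carbocycle by one atom, not by cyclisation of an open chain. No stereocentre is created, and C4 keeps its S configuration because it lies outside the reacting atoms and carries no acidic hydrogen under these conditions. The step needs aryl-over-methylene migration, which the better migratory aptitude of the aryl carbon against an unsubstituted primary CH2 secures (ring B is deliberately not yet on C3), and it needs the peracid to choose the ketone over ring D, which the para carbamate (one of three donor oxygens turned into a poor donor), the flanked ring D positions and the absence of alkene, acetal or amine sites secure. Because no acid-labile group is present, a sulfonic acid co-catalyst may replace the buffer if conversion is slow.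

Step 7
Reactants: 8 (4S)-7-(benzyloxy)-4-ArD-3,4-dihydrocoumarin
Product: 10 methyl (3S)-3-[4-(benzyloxy)-2-(methoxymethoxy)phenyl]-3-ArD-propanoate, via phenol ester 9 (not isolated)
Conditions: NaOMe (1.05 equiv), MeOH/THF, 0 °C; evaporate; MOMCl, DMF, 0 °C to rt
Reagents that add atoms: sodium methoxide, C[O-].[Na+]; chloromethyl methyl ether, COCCl
Why: Methoxide opens the aryl lactone by acyl substitution and the sodium phenoxide is alkylated in the same flask by the chloromethyl ether (Williamson type), the small acetal keeping the crowded step 10 as open as possible while the O1–C8a bond and the stereocentre stay untouched.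

Step 8
Reactants: 11 2,6-dimethoxyphenol
Product: 12 2-(benzyloxy)-1,3-dimethoxybenzene
Conditions: BnBr, K2CO3, DMF, 60 °C
Reagents that add atoms: benzyl bromide, BrCc1ccccc1
Why: Williamson ether synthesis, which the flanked phenoxide still undergoes readily with benzyl bromide in a dipolar solvent.

Step 9
Reactants: 12 2-(benzyloxy)-1,3-dimethoxybenzene
Product: 13 2-(benzyloxy)-4-bromo-1,3-dimethoxybenzene (ArB–Br)
Conditions: NBS, MeCN, 0 °C to rt
Reagents that add atoms: N-bromosuccinimide, O=C1CCC(=O)N1Br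
Why: Electrophilic aromatic bromination should go to the position para to one methoxy and ortho to the other, since the flanked central benzyloxy group is twisted out of conjugation and activates its own para position only weakly.

Step 10
Reactants: 10 methyl (3S)-3-[4-(benzyloxy)-2-(methoxymethoxy)phenyl]-3-ArD-propanoate; 13 2-(benzyloxy)-4-bromo-1,3-dimethoxybenzene
Product: 14 methyl (2RS,3S)-2-ArB-3-[4-(benzyloxy)-2-(methoxymethoxy)phenyl]-3-ArD-propanoate
Conditions: LiHMDS (2.5 equiv), Pd(OAc)2 (5 mol %), P(t-Bu)3·HBF4 (10 mol %), toluene, rt to 60 °C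
Reagents that add atoms: none
Why: Palladium-catalysed α-arylation of an ester enolate (Buchwald–Hartwig type), in which oxidative addition of 13, transmetalation with the lithium enolate of 10 and reductive elimination should form the C–aryl bond, the new centre next to the ester arising as a mixture that step 11 corrects while the non-acidic 3S centre stays.

Step 11
Reactants: 14 methyl (2RS,3S)-2-ArB-3-[4-(benzyloxy)-2-(methoxymethoxy)phenyl]-3-ArD-propanoate
Product: 17 (3R,4S)-3-ArB-7-(benzyloxy)-4-ArD-chroman-2-one (trans), via phenol ester 15 (not isolated), via lactone epimer mixture 16 (not isolated)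
Conditions: p-TsOH·H2O (0.2 equiv), MeOH/CH2Cl2, 40 °C; evaporate; toluene, 100 °C, 4 Å MS; then DBU (0.5 equiv), rt
Reagents that add atoms: none
Why: Acid-catalysed acetal cleavage, then acid-catalysed lactonisation with loss of methanol (6-exo-trig acyl substitution), then base-mediated epimerisation through the lactone enolate, which should settle on the trans (3R,4S) isomer because the two aryl groups avoid each other there, C4 having no acidic hydrogen and therefore fixing the absolute sense.

Step 12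
Reactants: 17 (3R,4S)-3-ArB-7-(benzyloxy)-4-ArD-chroman-2-one
Product: 18 (2R,3S)-2-ArB-3-[4-(benzyloxy)-2-hydroxyphenyl]-3-ArD-propan-1-ol
Conditions: LiBH4, THF, 0 °C to rt
Reagents that add atoms: none
Why: Hydride reduction of the activated aryl lactone to the phenol and primary alcohol is fast at low temperature, which limits enolisation at the α-centre, and LiBH4 leaves the carbamate alone.

Step 13
Reactants: 18 (2R,3S)-2-ArB-3-[4-(benzyloxy)-2-hydroxyphenyl]-3-ArD-propan-1-ol
Product: 19 (3R,4S)-3-ArB-7-(benzyloxy)-4-ArD-chroman (protected isoflavan)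
Conditions: PPh3, DIAD, THF (0.01 M), 0 °C to rt
Reagents that add atoms: none
Why: Intramolecular Mitsunobu etherification, in which the phenol protonates the betaine and displaces the activated primary alcohol (6-exo-tet), re-forming the O1–C2 bond without touching C3 or C4.

Step 14
Reactants: 19 (3R,4S)-3-ArB-7-(benzyloxy)-4-ArD-chroman
Product: 20 3,5-bis(benzyloxy)-4-[(3R,4S)-3-ArB-7-(benzyloxy)chroman-4-yl]phenol
Conditions: LiAlH4 (excess), THF, reflux; Rochelle salt work-up
Reagents that add atoms: none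
Why: Reductive cleavage of the aryl carbamate by hydride attack at the carbamoyl carbon should release the phenoxide under non-acidic conditions that benzyl ethers, methyl ethers and the chroman tolerate.

Step 15
Reactants: 20 3,5-bis(benzyloxy)-4-[(3R,4S)-3-ArB-7-(benzyloxy)chroman-4-yl]phenol
Product: 21 1-{4,6-bis(benzyloxy)-2-hydroxy-5-[(3R,4S)-3-ArB-7-(benzyloxy)chroman-4-yl]phenyl}ethanone
Conditions: Ac2O (1.3 equiv), BF3·OEt2, CH2Cl2, 0 °C to rt; aq. NaHCO3
Reagents that add atoms: acetic anhydride, CC(=O)OC(C)=O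
Why: Friedel–Crafts acylation directed by the free phenol, since the two equivalent ring D positions ortho to the hydroxyl are the most nucleophilic carbons of the molecule and the hydrogen-bonded ortho-hydroxy ketone formed is deactivated towards a second acylation.

Step 16
Reactants: 21 1-{4,6-bis(benzyloxy)-2-hydroxy-5-[(3R,4S)-3-ArB-7-(benzyloxy)chroman-4-yl]phenyl}ethanone
Product: 23 5,7-bis(benzyloxy)-6-[(3R,4S)-3-ArB-7-(benzyloxy)chroman-4-yl]-4H-chromen-4-one, via enaminone 22 (not isolated)
Conditions: Me2NCH(OMe)2, toluene, 90 °C; evaporate; aq. HCl (1 M), CH2Cl2, rt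
Reagents that add atoms: N,N-dimethylformamide dimethyl acetal, COC(OC)N(C)C
Why: Condensation of the methyl ketone with the formamide acetal gives the enaminone, and acid-promoted conjugate addition of the ortho hydroxyl with loss of dimethylamine closes the pyranone (6-endo-trig), the oxygen para to the C4 substituent being the only free hydroxyl so that ring F can close in one direction only.

Step 17
Reactants: 23 5,7-bis(benzyloxy)-6-[(3R,4S)-3-ArB-7-(benzyloxy)chroman-4-yl]-4H-chromen-4-one; 24 [4-(benzyloxy)phenyl]boronic acid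
Product: 25 (2S)-5,7-bis(benzyloxy)-2-[4-(benzyloxy)phenyl]-6-[(3R,4S)-3-ArB-7-(benzyloxy)chroman-4-yl]chroman-4-one
Conditions: [Rh(OH)(cod)]2 (3 mol %), (S)-MeO-F12-BIPHEP (7 mol %), toluene/H2O, 40 °C
Reagents that add atoms: none
Why: Rhodium-catalysed asymmetric 1,4-addition of the arylboronic acid to the chromone (Hayashi–Miyaura reaction), in which the aryl–rhodium species adds to C2 on the face left open by the C2-symmetric bisphosphine and should set the 2S centre under catalyst control far from the existing centres, base-free conditions avoiding ring opening of the flavanone.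

Step 18
Reactants: 25 (2S)-5,7-bis(benzyloxy)-2-[4-(benzyloxy)phenyl]-6-[(3R,4S)-3-ArB-7-(benzyloxy)chroman-4-yl]chroman-4-one
Product: 26 (2S)-5,7-dihydroxy-6-[(3R,4S)-7-hydroxy-3-(3-hydroxy-2,4-dimethoxyphenyl)chroman-4-yl]-2-(4-hydroxyphenyl)chroman-4-one (CNP0267463.1)
Conditions: H2 (1 atm), 10 % Pd/C, EtOAc/MeOH, rt
Reagents that add atoms: none
Why: Catalytic hydrogenolysis should cleave the five benzylic C–O bonds while the chroman C–O bonds, the aryl ketone and the three stereocentres survive under one atmosphere of hydrogen at room temperature.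

Compound list
1 | 3,5-bis(benzyloxy)phenol | Oc1cc(OCc2ccccc2)cc(OCc2ccccc2)c1 | starting material
2 | 2,6-bis(benzyloxy)-4-hydroxybenzaldehyde | O=Cc1c(OCc2ccccc2)cc(O)cc1OCc1ccccc1 | intermediate
3 | 3,5-bis(benzyloxy)-4-formylphenyl N,N-diisopropylcarbamate | CC(C)N(C(C)C)C(=O)Oc1cc(OCc2ccccc2)c(C=O)c(OCc2ccccc2)c1 | intermediate
4 | 1-(2-bromo-5-hydroxyphenyl)ethanone | CC(=O)c1cc(O)ccc1Br | starting material
5 | 1-[5-(benzyloxy)-2-bromophenyl]ethanone | CC(=O)c1cc(OCc2ccccc2)ccc1Br | intermediate
6 | (E)-1-[5-(benzyloxy)-2-bromophenyl]-3-ArD-prop-2-en-1-one | O=C(/C=C/c1c(OCc2ccccc2)cc(OC(=O)N(C(C)C)C(C)C)cc1OCc1ccccc1)c1cc(OCc2ccccc2)ccc1Br | intermediate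
7 | (3S)-6-(benzyloxy)-3-ArD-indan-1-one | O=C1C[C@H](c2c(OCc3ccccc3)cc(OC(=O)N(C(C)C)C(C)C)cc2OCc2ccccc2)c2ccc(OCc3ccccc3)cc12 | intermediate
8 | (4S)-7-(benzyloxy)-4-ArD-3,4-dihydrocoumarin | O=C1C[C@H](c2c(OCc3ccccc3)cc(OC(=O)N(C(C)C)C(C)C)cc2OCc2ccccc2)c2ccc(OCc3ccccc3)cc2O1 | intermediate
9 | methyl (3S)-3-[4-(benzyloxy)-2-hydroxyphenyl]-3-ArD-propanoate (formed in the flask as its sodium phenoxide) | COC(=O)C[C@H](c1c(OCc2ccccc2)cc(OC(=O)N(C(C)C)C(C)C)cc1OCc1ccccc1)c1ccc(OCc2ccccc2)cc1O | intermediate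
10 | methyl (3S)-3-[4-(benzyloxy)-2-(methoxymethoxy)phenyl]-3-ArD-propanoate | COC(=O)C[C@H](c1c(OCc2ccccc2)cc(OC(=O)N(C(C)C)C(C)C)cc1OCc1ccccc1)c1ccc(OCc2ccccc2)cc1OCOC | intermediate
11 | 2,6-dimethoxyphenol | COc1cccc(OC)c1O | starting material
12 | 2-(benzyloxy)-1,3-dimethoxybenzene | COc1cccc(OC)c1OCc1ccccc1 | intermediate
13 | 2-(benzyloxy)-4-bromo-1,3-dimethoxybenzene | COc1ccc(Br)c(OC)c1OCc1ccccc1 | intermediate
14 | methyl (2RS,3S)-2-ArB-3-[4-(benzyloxy)-2-(methoxymethoxy)phenyl]-3-ArD-propanoate | COC(=O)C(c1ccc(OC)c(OCc2ccccc2)c1OC)[C@H](c1c(OCc2ccccc2)cc(OC(=O)N(C(C)C)C(C)C)cc1OCc1ccccc1)c1ccc(OCc2ccccc2)cc1OCOC | intermediate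
15 | methyl (2RS,3S)-2-ArB-3-[4-(benzyloxy)-2-hydroxyphenyl]-3-ArD-propanoate (formed in the flask) | COC(=O)C(c1ccc(OC)c(OCc2ccccc2)c1OC)[C@H](c1c(OCc2ccccc2)cc(OC(=O)N(C(C)C)C(C)C)cc1OCc1ccccc1)c1ccc(OCc2ccccc2)cc1O | intermediate
16 | (3RS,4S)-3-ArB-7-(benzyloxy)-4-ArD-chroman-2-one (formed in the flask) | COc1ccc(C2C(=O)Oc3cc(OCc4ccccc4)ccc3[C@H]2c2c(OCc3ccccc3)cc(OC(=O)N(C(C)C)C(C)C)cc2OCc2ccccc2)c(OC)c1OCc1ccccc1 | intermediate
17 | (3R,4S)-3-ArB-7-(benzyloxy)-4-ArD-chroman-2-one | COc1ccc([C@@H]2C(=O)Oc3cc(OCc4ccccc4)ccc3[C@H]2c2c(OCc3ccccc3)cc(OC(=O)N(C(C)C)C(C)C)cc2OCc2ccccc2)c(OC)c1OCc1ccccc1 | intermediate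
18 | (2R,3S)-2-ArB-3-[4-(benzyloxy)-2-hydroxyphenyl]-3-ArD-propan-1-ol | COc1ccc([C@H](CO)[C@H](c2c(OCc3ccccc3)cc(OC(=O)N(C(C)C)C(C)C)cc2OCc2ccccc2)c2ccc(OCc3ccccc3)cc2O)c(OC)c1OCc1ccccc1 | intermediate
19 | (3R,4S)-3-ArB-7-(benzyloxy)-4-ArD-chroman | COc1ccc([C@@H]2COc3cc(OCc4ccccc4)ccc3[C@H]2c2c(OCc3ccccc3)cc(OC(=O)N(C(C)C)C(C)C)cc2OCc2ccccc2)c(OC)c1OCc1ccccc1 | intermediate
20 | 3,5-bis(benzyloxy)-4-[(3R,4S)-3-ArB-7-(benzyloxy)chroman-4-yl]phenol | COc1ccc([C@@H]2COc3cc(OCc4ccccc4)ccc3[C@H]2c2c(OCc3ccccc3)cc(O)cc2OCc2ccccc2)c(OC)c1OCc1ccccc1 | intermediate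
21 | 1-{4,6-bis(benzyloxy)-2-hydroxy-5-[(3R,4S)-3-ArB-7-(benzyloxy)chroman-4-yl]phenyl}ethanone | COc1ccc([C@@H]2COc3cc(OCc4ccccc4)ccc3[C@H]2c2c(OCc3ccccc3)cc(O)c(C(C)=O)c2OCc2ccccc2)c(OC)c1OCc1ccccc1 | intermediate
22 | (E)-1-{4,6-bis(benzyloxy)-2-hydroxy-5-[(3R,4S)-3-ArB-7-(benzyloxy)chroman-4-yl]phenyl}-3-(dimethylamino)prop-2-en-1-one (formed in the flask) | COc1ccc([C@@H]2COc3cc(OCc4ccccc4)ccc3[C@H]2c2c(OCc3ccccc3)cc(O)c(C(=O)/C=C/N(C)C)c2OCc2ccccc2)c(OC)c1OCc1ccccc1 | intermediate
23 | 5,7-bis(benzyloxy)-6-[(3R,4S)-3-ArB-7-(benzyloxy)chroman-4-yl]-4H-chromen-4-one | COc1ccc([C@@H]2COc3cc(OCc4ccccc4)ccc3[C@H]2c2c(OCc3ccccc3)cc3occc(=O)c3c2OCc2ccccc2)c(OC)c1OCc1ccccc1 | intermediate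
24 | [4-(benzyloxy)phenyl]boronic acid | OB(O)c1ccc(OCc2ccccc2)cc1 | starting material
25 | (2S)-5,7-bis(benzyloxy)-2-[4-(benzyloxy)phenyl]-6-[(3R,4S)-3-ArB-7-(benzyloxy)chroman-4-yl]chroman-4-one | COc1ccc([C@@H]2COc3cc(OCc4ccccc4)ccc3[C@H]2c2c(OCc3ccccc3)cc3c(c2OCc2ccccc2)C(=O)C[C@@H](c2ccc(OCc4ccccc4)cc2)O3)c(OC)c1OCc1ccccc1 | intermediate
26 | (2S)-5,7-dihydroxy-6-[(3R,4S)-7-hydroxy-3-(3-hydroxy-2,4-dimethoxyphenyl)chroman-4-yl]-2-(4-hydroxyphenyl)chroman-4-one | COc1ccc([C@@H]2COc3cc(O)ccc3[C@H]2c2c(O)cc3c(c2O)C(=O)C[C@@H](c2ccc(O)cc2)O3)c(OC)c1O | target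

Total steps: 18. Longest linear sequence: 15 steps (from 1 through steps 1, 2, 4 to 7 and 10 to 18).

Steps most likely to fail

Step 10. Reductive elimination at the crowded arylpalladium enolate (a benzhydryl-type neighbour on one side, an ortho-methoxy aryl group on the other) may be too slow, so that the enolate is only reprotonated or the aryl bromide is reduced. The fallback inverts the polarity at the α-carbon. It sets out from ester 10, which is brominated through its lithium enolate (LiHMDS, THF, −78 °C; then CBr4) to methyl (2RS,3S)-2-bromo-3-[4-(benzyloxy)-2-(methoxymethoxy)phenyl]-3-ArD-propanoate F1. F1 is then joined to bromide 13 by nickel-catalysed reductive cross-electrophile coupling (NiBr2(dme), 4,4′-di-tert-butyl-2,2′-bipyridine, Mn powder, DMA), a radical C–C bond formation that should tolerate more crowding. The product is 14, and the route continues with step 11.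

Step 5. Arylpalladation of the β-carbon, shielded on both faces by the two ortho benzyloxy groups, may lose against formate reduction of the arylpalladium bromide, or the ligand may discriminate the enone faces poorly. The fallback replaces the halide by boron and palladium by rhodium, so that no hydride source is present. It sets out from ketone 5: Miyaura borylation (B2pin2, PdCl2(dppf), KOAc, dioxane, 80 °C) gives 1-[5-(benzyloxy)-2-(4,4,5,5-tetramethyl-1,3,2-dioxaborolan-2-yl)phenyl]ethanone F2. Claisen–Schmidt condensation of F2 with aldehyde 3 gives (E)-1-[5-(benzyloxy)-2-(4,4,5,5-tetramethyl-1,3,2-dioxaborolan-2-yl)phenyl]-3-ArD-prop-2-en-1-one F3. Rhodium-catalysed asymmetric intramolecular 1,4-addition ([RhCl(C2H4)2]2, chiral diene ligand, aq. K3PO4, toluene) closes the five-membered ring to 7, and the route continues with step 6.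

Step 6. Electrophilic hydroxylation of ring D by the peracid may outrun a slow oxygen insertion. The fallback brings the aryl–oxygen bond in with the nucleophile instead of inserting it. It sets out from aldehyde 3: Knoevenagel condensation with Meldrum's acid gives 5-(ArD-methylidene)-2,2-dimethyl-1,3-dioxane-4,6-dione F4. Rhodium-catalysed asymmetric conjugate addition of [4-(benzyloxy)-2-hydroxyphenyl]boronic acid ([RhCl(C2H4)2]2, chiral diene ligand, aq. KOH, dioxane) gives 5-{(S)-[4-(benzyloxy)-2-hydroxyphenyl](ArD)methyl}-2,2-dimethyl-1,3-dioxane-4,6-dione F5. Heating F5 in toluene lactonises it with loss of acetone and carbon dioxide to 8, where the route continues with step 7; steps 4 to 6 are then not needed.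

Further compounds
F1 | step 10 | methyl (2RS,3S)-2-bromo-3-[4-(benzyloxy)-2-(methoxymethoxy)phenyl]-3-ArD-propanoate | COC(=O)C(Br)[C@H](c1c(OCc2ccccc2)cc(OC(=O)N(C(C)C)C(C)C)cc1OCc1ccccc1)c1ccc(OCc2ccccc2)cc1OCOC
F2 | step 5 | 1-[5-(benzyloxy)-2-(4,4,5,5-tetramethyl-1,3,2-dioxaborolan-2-yl)phenyl]ethanone | CC(=O)c1cc(OCc2ccccc2)ccc1B1OC(C)(C)C(C)(C)O1
F3 | step 5 | (E)-1-[5-(benzyloxy)-2-(4,4,5,5-tetramethyl-1,3,2-dioxaborolan-2-yl)phenyl]-3-ArD-prop-2-en-1-one | O=C(/C=C/c1c(OCc2ccccc2)cc(OC(=O)N(C(C)C)C(C)C)cc1OCc1ccccc1)c1cc(OCc2ccccc2)ccc1B1OC(C)(C)C(C)(C)O1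
F4 | step 6 | 5-(ArD-methylidene)-2,2-dimethyl-1,3-dioxane-4,6-dione | CC(C)N(C(C)C)C(=O)Oc1cc(OCc2ccccc2)c(C=C2C(=O)OC(C)(C)OC2=O)c(OCc2ccccc2)c1
F5 | step 6 | 5-{(S)-[4-(benzyloxy)-2-hydroxyphenyl](ArD)methyl}-2,2-dimethyl-1,3-dioxane-4,6-dione | CC1(C)OC(=O)C([C@H](c2c(OCc3ccccc3)cc(OC(=O)N(C(C)C)C(C)C)cc2OCc2ccccc2)c2ccc(OCc3ccccc3)cc2O)C(=O)O1
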